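**Strategy.** The cyclohexane is disconnected at C2–C3 and C1–C6. The cis methines C1/C2 come from a chiral cis dienophile; the 1,3-dimethyl four-carbon unit C3–C6, which later carries all four ring oxygens, is the diene of 4,6-dimethyl-2-pyrone. One thermal operation (cycloaddition, then CO2 loss) closes the carbocycle, sets C1 and C2 in absolute terms and leaves a C3=C4–C5=C6 diene for face-selective oxygenation. The precursors are the commercial pyrone and crystalline (5R)-5-(l-menthyloxy)furan-2(5H)-one, whose acetal carbon becomes the C2 methyl and whose carbonyl becomes C7. The triene–pyrone arm is attached late by two olefinations.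

Key step: step 3

Remark (numbering and stereochemistry, read from the SMILES): ring carbons run C1 (CH bearing the chain) to C6 (CHOH), chain carbons C7–C12 outward from the ring; the four ring oxygens are mutually cis and lie trans to the C1 and C2 carbon substituents.

Remark (structure check): the stated precursors and cycloadduct are mutually consistent and map onto the target enantiomer, so no structure was changed.

**Route**

Step 1
Reactants: 1 furfural
Product: 2 5-hydroxyfuran-2(5H)-one
Conditions: O2, rose bengal (cat.), hν, MeOH, rt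
Reagents that add atoms: oxygen, O=O
Why: Singlet-oxygen [4+2] addition to the furan and methanol-assisted fragmentation of the endoperoxide (the formyl carbon leaves as methyl formate) is the standard photooxygenation route to this racemic hydroxybutenolide.

Step 2
Reactants: 2 5-hydroxyfuran-2(5H)-one; 3 (−)-menthol
Product: 5 (5R)-5-(l-menthyloxy)furan-2(5H)-one, via 5S epimer 4 (not isolated)
Conditions: CSA (cat.), toluene, reflux, Dean–Stark; crystallisation from petroleum ether, mother liquor re-equilibrated with CSA and recrystallised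
Reagents that add atoms: none
Why: Acid-catalysed acetalisation gives both C5 epimers, which interconvert under the acid while the less soluble 5R epimer crystallises, so the acetal centre is set by crystallisation-driven epimerisation.

Step 3
Reactants: 5 (5R)-5-(l-menthyloxy)furan-2(5H)-one; 6 4,6-dimethyl-2H-pyran-2-one
Product: 8 cis-fused 3-(l-menthyloxy)-4,6-dimethyl-3a,7a-dihydroisobenzofuran-1(3H)-one, via bridged lactone 7 (not isolated)
Conditions: neat in excess 6 (8 equiv), BHT (cat.), argon, sealed tube, 140 °C
Reagents that add atoms: none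
Why: A thermal [4+2] cycloaddition between pyrone C3/C6 and the electron-poor butenolide alkene should give the bridged 2-oxabicyclo[2.2.2]octenone 7, which expels CO2 by retro-[4+2] at the same temperature to unveil the C3=C4–C5=C6 diene. The closest known chemistry is the 2-pyrone Diels–Alder/decarboxylation route to cyclohexa-1,3-dienes, combined with the anti-selective cycloadditions of 5-alkoxybutenolides. The carbocycle is closed by the concerted intermolecular cycloaddition itself, C2–C3 and C1–C6 forming in one event. C1 and C2 are set cis by suprafacial addition to the Z-alkene, and their absolute sense by the acetal carbon, since the diene should approach the face anti to the menthyloxy group. The step needs the butenolide β-carbon to join the methyl-bearing pyrone C6 and the α-carbon to join pyrone C3, the orientation usually seen when 2-pyrones add acceptor alkenes (acceptor carbon next to the carbonyl-side bridgehead); the two methyl groups may erode it, and this is the main risk of the route, whereas endo/exo selectivity is immaterial because both bridgeheads become sp2. A large excess of molten pyrone, BHT and exclusion of air and acid should hold back a second cycloaddition of 8, polymerisation and aromatisation.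

Step 4
Reactants: 8 cis-fused 3-(l-menthyloxy)-4,6-dimethyl-3a,7a-dihydroisobenzofuran-1(3H)-one
Product: 10 cis-ene-diol lactone acetal, via endoperoxide 9 (not isolated)
Conditions: O2, TPP (cat.), hν, CH2Cl2, −20 °C; then thiourea, MeOH, rt
Reagents that add atoms: oxygen, O=O
Why: Singlet-oxygen [4+2] cycloaddition to the s-cis diene should occur on the convex face anti to the cis-fused lactone, setting the C3 and C6 oxygens cis to each other and trans to the C1/C2 substituents, and thiourea then cleaves only the O–O bond (endoperoxide reduction) with retention at both carbons.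

Step 5
Reactants: 10 cis-ene-diol lactone acetal
Product: 11 C6 O-TBS ether of 10
Conditions: TBSOTf (1.1 equiv), 2,6-lutidine, CH2Cl2, −78 °C
Reagents that add atoms: tert-butyldimethylsilyl triflate, CC(C)(C)[Si](C)(C)OS(=O)(=O)C(F)(F)F
Why: Silyl triflate silylation at low temperature should discriminate the secondary allylic C6 hydroxyl from the tertiary C3 hydroxyl on steric grounds, which marks C6 before the second secondary hydroxyl (C4) exists.

Step 6
Reactants: 11 C6 O-TBS ether of 10
Product: 13 all-cis C3/C4/C5 triol C6 silyl ether, via osmate ester 12 (not isolated)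
Conditions: OsO4 (1.05 equiv), TMEDA (1.1 equiv), CH2Cl2, −78 °C; then sat. aq NaHSO3, THF, 40 °C
Reagents that add atoms: osmium tetroxide, O=[Os](=O)(=O)=O
Why: In this hydrogen-bond-directed syn-dihydroxylation the OsO4·TMEDA complex is delivered by the free C3 hydroxyl to the hydroxyl-bearing face, which is also the face away from the C3 methyl and the lactone, so C4 and C5 are set with all four ring oxygens cis.

Step 7
Reactants: 13 all-cis C3/C4/C5 triol C6 silyl ether
Product: 14 dithiane acid
Conditions: HS(CH2)3SH (1.5 equiv), BF3·OEt2, CH2Cl2, −30 → 0 °C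
Reagents that add atoms: propane-1,3-dithiol, SCCCS
Why: Lewis-acid transthioacetalisation of the pseudo-ester (an acylal-type acetal) opens the lactone to an oxocarbenium ion that the dithiol traps before displacing menthol, leaving a dithiane on the former acetal carbon and the free C7 carboxylic acid, so the two carbons stay differentiated and C2 is not touched.

Step 8
Reactants: 14 dithiane acid
Product: 15 C2-methyl acid
Conditions: Raney Ni (W-2, washed neutral), EtOH, rt → 50 °C
Reagents that add atoms: none
Why: Raney-nickel desulfurisation (Mozingo reduction) converts the dithiane into the C2 methyl group without affecting alcohols, silyl ether or carboxylic acid.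

Step 9
Reactants: 15 C2-methyl acid
Product: 16 C7 primary alcohol
Conditions: BH3·THF (excess), THF, 0 °C → rt; then MeOH, aqueous work-up
Reagents that add atoms: none
Why: Borane reduces the carboxylic acid chemoselectively through its acyloxyborane to the primary alcohol, the free hydroxyls being only transiently borylated and C1 never enolised.

Step 10
Reactants: 16 C7 primary alcohol
Product: 17 C7 aldehyde
Conditions: TEMPO (0.2 equiv), PhI(OAc)2 (1.2 equiv), CH2Cl2, rt
Reagents that add atoms: none
Why: The oxoammonium (TEMPO/PhI(OAc)2) oxidation is selective for primary over hindered secondary alcohols and runs without base, so the C4 hydroxyl survives and the equatorial, thermodynamically preferred C1 centre is kept.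

Step 11
Reactants: 17 C7 aldehyde; 18 2-(triphenylphosphoranylidene)propanal
Product: 19 (E)-enal
Conditions: 18 (1.5 equiv), toluene, 90 °C
Reagents that add atoms: none
Why: Wittig olefination with the formyl-stabilised ylide should give the (E)-2-methyl enal directly (C7=C8, E by thermodynamic control with stabilised ylides) under neutral conditions that spare C1 and the β-silyloxy group.

Step 12
Reactants: 20 methyl 2-methyl-3-oxopentanoate; 21 N-methoxy-N-methylpropanamide
Product: 22 methyl 2,4-dimethyl-3,5-dioxoheptanoate
Conditions: LDA (2.2 equiv), THF, −78 → 0 °C; then 21, −78 → 0 °C; aq HCl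
Reagents that add atoms: none
Why: γ-Acylation of the β-keto ester dianion with a Weinreb amide stops at the ketone because the chelated tetrahedral intermediate persists until work-up; the enolisable stereocentres are of no consequence.

Step 13
Reactants: 22 methyl 2,4-dimethyl-3,5-dioxoheptanoate
Product: 23 6-ethyl-4-hydroxy-3,5-dimethyl-2H-pyran-2-one
Conditions: DBU, toluene, 80 °C
Reagents that add atoms: none
Why: Base-mediated enol lactonisation (acyl substitution of the ester by the C5 enolate oxygen) closes the 4-hydroxy-2-pyrone with loss of methanol.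

Step 14
Reactants: 23 6-ethyl-4-hydroxy-3,5-dimethyl-2H-pyran-2-one
Product: 24 6-ethyl-2-methoxy-3,5-dimethyl-4H-pyran-4-one
Conditions: MeOTf, CH2Cl2, rt; aq NaHCO3
Reagents that add atoms: methyl triflate, COS(=O)(=O)C(F)(F)F
Why: The hard methylating agent attacks the most basic site of the neutral hydroxypyrone, the lactone carbonyl oxygen, and loss of the 4-OH proton gives the 2-methoxy-4-pyrone and not the 4-methoxy-2-pyrone (regioselective O-methylation).

Step 15
Reactants: 24 6-ethyl-2-methoxy-3,5-dimethyl-4H-pyran-4-one; 25 (tert-butyldimethylsilyloxy)acetaldehyde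
Product: 26 pyrone aldol adduct
Conditions: LiHMDS, THF, −78 °C; then 25; AcOH quench
Reagents that add atoms: none
Why: Deprotonation of the 6-ethyl group gives the extended pyrone enolate, which adds 1,2 to the aldehyde (vinylogous aldol addition); both new stereocentres are removed in the next step.

Step 16
Reactants: 26 pyrone aldol adduct
Product: 28 (E)-allylic silyl ether pyrone, via mesylate 27 (not isolated)
Conditions: MsCl, Et3N, CH2Cl2, 0 °C; then DBU, rt
Reagents that add atoms: none
Why: Mesylation followed by E1cB elimination through the acidic pyrone CH completes the aldol condensation, and the E alkene (pyrone trans to CH2) should form as the less strained conjugated product, setting C11=C12.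

Step 17
Reactants: 28 (E)-allylic silyl ether pyrone
Product: 29 (E)-allylic bromide pyrone
Conditions: Ph3PBr2, CH2Cl2, 0 °C → rt
Reagents that add atoms: dibromotriphenylphosphorane, BrP(Br)(c1ccccc1)(c1ccccc1)c1ccccc1
Why: Dibromotriphenylphosphorane converts primary allylic silyl ethers directly into bromides through an alkoxyphosphonium ion (Appel-type SN2 at the unhindered CH2), so the alkene geometry is kept.

Step 18
Reactants: 29 (E)-allylic bromide pyrone
Product: 30 (E)-allylic phosphonate pyrone
Conditions: P(OEt)3 (neat), 100 °C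
Reagents that add atoms: triethyl phosphite, CCOP(OCC)OCC
Why: The Michaelis–Arbuzov reaction of the primary allylic bromide gives the phosphonate by SN2 at CH2 and loss of bromoethane.

Step 19
Reactants: 19 (E)-enal; 30 (E)-allylic phosphonate pyrone
Product: 31 all-E triene–pyrone triol silyl ether
Conditions: 30 (1.5 equiv), LiHMDS, THF, −78 °C; then 19, −78 → 0 °C
Reagents that add atoms: none
Why: Horner–Wadsworth–Emmons olefination of the enal with the lithiated allylic phosphonate should form C9=C10 with E geometry, and the stabilised anion is too weak a base to deprotonate the free hydroxyls.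

Step 20
Reactants: 31 all-E triene–pyrone triol silyl ether
Product: 32 C4 acetate of 31
Conditions: Ac2O, pyridine, DMAP (cat.), CH2Cl2, 0 °C → rt
Reagents that add atoms: acetic anhydride, CC(=O)OC(C)=O
Why: DMAP-catalysed acylation should reach the only free secondary hydroxyl (C4) ahead of the two axial tertiary hydroxyls while C6 is blocked by silicon (chemoselective acetylation).

Step 21
Reactants: 32 C4 acetate of 31
Product: 33 amaurone A
Conditions: HF·pyridine, pyridine, THF, 0 °C → rt
Reagents that add atoms: none
Why: Buffered fluoride desilylation cleaves the Si–O bond under mildly acidic conditions that should neither move the acetyl group nor harm the methoxypyrone and the triene.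

**Compound list**

1 | furfural | O=Cc1ccco1 | starting material
2 | 5-hydroxyfuran-2(5H)-one (racemic) | O=C1OC(O)C=C1 | intermediate
3 | (−)-menthol, (1R,2S,5R) | C[C@@H]1CC[C@H]([C@@H](C1)O)C(C)C | starting material
4 | (5S)-5-(l-menthyloxy)furan-2(5H)-one (epimer, equilibrated in the flask) | O=C1O[C@H](O[C@@H]2C[C@H](C)CC[C@H]2C(C)C)C=C1 | intermediate
5 | (5R)-5-(l-menthyloxy)furan-2(5H)-one | O=C1O[C@@H](O[C@@H]2C[C@H](C)CC[C@H]2C(C)C)C=C1 | intermediate
6 | 4,6-dimethyl-2H-pyran-2-one | CC1=CC(C)=CC(=O)O1 | starting material
7 | bridged cycloadduct: 2-oxabicyclo[2.2.2]oct-7-en-3-one with the menthyloxy γ-lactone cis-fused across the new ethano bridge (endo/exo mixture, bridgeheads undefined) | O=C1[C@@H]2[C@H]([C@H](O[C@@H]3C[C@H](C)CC[C@H]3C(C)C)O1)C4(C)C=C(C)C2C(=O)O4 | intermediate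
8 | cis-fused 3-(l-menthyloxy)-4,6-dimethyl-3a,7a-dihydroisobenzofuran-1(3H)-one, menthyloxy trans to the C3a–C4 bond (C7a = C1, C3a = C2, diene = C3–C6) | O=C1O[C@@H](O[C@@H]3C[C@H](C)CC[C@H]3C(C)C)[C@H]2[C@@H]1C=C(C)C=C2C | intermediate
9 | endoperoxide of 8: O–O bridge C3 to C6 on the face opposite the lactone, C4=C5 | O=C1[C@@H]2[C@H]([C@H](O[C@@H]3C[C@H](C)CC[C@H]3C(C)C)O1)[C@@](C)(OO4)C=C(C)[C@H]24 | intermediate
10 | cis-ene-diol: tertiary C3-OH and secondary C6-OH cis to each other and trans to the lactone, C4=C5 | O=C1[C@@H]2[C@H]([C@H](O[C@@H]3C[C@H](C)CC[C@H]3C(C)C)O1)[C@@](C)(O)C=C(C)[C@H]2O | intermediate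
11 | C6 O-TBS ether of 10 | O=C1[C@@H]2[C@H]([C@H](O[C@@H]3C[C@H](C)CC[C@H]3C(C)C)O1)[C@@](C)(O)C=C(C)[C@H]2O[Si](C)(C)C(C)(C)C | intermediate
12 | osmate(VI) ester of 11 across C4/C5 on the hydroxyl face, TMEDA chelate | O=C1[C@@H]2[C@H]([C@H](O[C@@H]3C[C@H](C)CC[C@H]3C(C)C)O1)[C@@](C)(O)[C@H]4O[Os](=O)(=O)O[C@@]4(C)[C@H]2O[Si](C)(C)C(C)(C)C.CN(C)CCN(C)C | intermediate
13 | lactone acetal with C3/C4/C5 triol and C6-OTBS, all four ring oxygens cis | O=C1[C@@H]2[C@H]([C@H](O[C@@H]3C[C@H](C)CC[C@H]3C(C)C)O1)[C@@](C)(O)[C@@H](O)[C@@](C)(O)[C@H]2O[Si](C)(C)C(C)(C)C | intermediate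
14 | dithiane acid: C1–CO2H, C2–(1,3-dithian-2-yl), C3/C4/C5 triol, C6-OTBS | OC(=O)[C@@H]1[C@H](C2SCCCS2)[C@@](C)(O)[C@@H](O)[C@@](C)(O)[C@H]1O[Si](C)(C)C(C)(C)C | intermediate
15 | C2-methyl acid (C1–CO2H cis to C2–CH3) | OC(=O)[C@@H]1[C@H](C)[C@@](C)(O)[C@@H](O)[C@@](C)(O)[C@H]1O[Si](C)(C)C(C)(C)C | intermediate
16 | C7 primary alcohol | OC[C@@H]1[C@H](C)[C@@](C)(O)[C@@H](O)[C@@](C)(O)[C@H]1O[Si](C)(C)C(C)(C)C | intermediate
17 | C7 aldehyde | O=C[C@@H]1[C@H](C)[C@@](C)(O)[C@@H](O)[C@@](C)(O)[C@H]1O[Si](C)(C)C(C)(C)C | intermediate
18 | 2-(triphenylphosphoranylidene)propanal | CC(C=O)=P(c1ccccc1)(c1ccccc1)c1ccccc1 | starting material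
19 | (E)-2-methyl enal (C7=C8, C9 aldehyde) | O=C/C(C)=C/[C@@H]1[C@H](C)[C@@](C)(O)[C@@H](O)[C@@](C)(O)[C@H]1O[Si](C)(C)C(C)(C)C | intermediate
20 | methyl 2-methyl-3-oxopentanoate | CCC(=O)C(C)C(=O)OC | starting material
21 | N-methoxy-N-methylpropanamide | CCC(=O)N(C)OC | starting material
22 | methyl 2,4-dimethyl-3,5-dioxoheptanoate (stereoisomer/tautomer mixture) | CCC(=O)C(C)C(=O)C(C)C(=O)OC | intermediate
23 | 6-ethyl-4-hydroxy-3,5-dimethyl-2H-pyran-2-one | CCC1=C(C)C(O)=C(C)C(=O)O1 | intermediate
24 | 6-ethyl-2-methoxy-3,5-dimethyl-4H-pyran-4-one | CCc1oc(OC)c(C)c(=O)c1C | intermediate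
25 | (tert-butyldimethylsilyloxy)acetaldehyde | O=CCO[Si](C)(C)C(C)(C)C | starting material
26 | 6-[4-(TBS-oxy)-3-hydroxybutan-2-yl]-2-methoxy-3,5-dimethyl-4H-pyran-4-one (diastereomer mixture) | COc1oc(C(C)C(O)CO[Si](C)(C)C(C)(C)C)c(C)c(=O)c1C | intermediate
27 | 3-O-mesylate of 26 | COc1oc(C(C)C(OS(C)(=O)=O)CO[Si](C)(C)C(C)(C)C)c(C)c(=O)c1C | intermediate
28 | 6-[(E)-4-(TBS-oxy)but-2-en-2-yl]-2-methoxy-3,5-dimethyl-4H-pyran-4-one | COc1oc(/C(C)=C/CO[Si](C)(C)C(C)(C)C)c(C)c(=O)c1C | intermediate
29 | 6-[(E)-4-bromobut-2-en-2-yl]-2-methoxy-3,5-dimethyl-4H-pyran-4-one | COc1oc(/C(C)=C/CBr)c(C)c(=O)c1C | intermediate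
30 | diethyl [(E)-3-(6-methoxy-3,5-dimethyl-4-oxo-4H-pyran-2-yl)but-2-en-1-yl]phosphonate | COc1oc(/C(C)=C/CP(=O)(OCC)OCC)c(C)c(=O)c1C | intermediate
31 | all-E triene–pyrone with ring C3/C4/C5 triol and C6-OTBS | COc1oc(/C(C)=C/C=C/C(C)=C/[C@@H]2[C@H](C)[C@@](C)(O)[C@@H](O)[C@@](C)(O)[C@H]2O[Si](C)(C)C(C)(C)C)c(C)c(=O)c1C | intermediate
32 | C4 acetate of 31 | COc1oc(/C(C)=C/C=C/C(C)=C/[C@@H]2[C@H](C)[C@@](C)(O)[C@@H](OC(C)=O)[C@@](C)(O)[C@H]2O[Si](C)(C)C(C)(C)C)c(C)c(=O)c1C | intermediate
33 | amaurone A | COc1oc(/C(C)=C/C=C/C(C)=C/[C@@H]2[C@H](C)[C@@](C)(O)[C@@H](OC(C)=O)[C@@](C)(O)[C@H]2O)c(C)c(=O)c1C | target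

**Step count.** Total: 21 steps. Longest linear sequence: 14 steps (steps 1–11, then 19–21, from furfural); the pyrone branch (steps 12–18) joins at step 19.

**Steps most likely to fail (in order of risk)**

Step 3. The cycloaddition may be slow, the diene may add in the opposite orientation (pyrone C3 to the β-carbon), and the product diene may be consumed by a second cycloaddition. The fallback commits the orientation with a removable halogen. Pyrone 6 would be brominated at C3 (NBS, DMF) to 3-bromo-4,6-dimethyl-2H-pyran-2-one F1. 3-Bromo-2-pyrones are established ambiphilic dienes that react at lower temperature and place the acceptor-bearing alkene carbon next to the brominated terminus. F1 and 5 (toluene, 100–120 °C) should therefore pass through the bridged bromo lactone F2 (not isolated) and, after CO2 loss, give 7-bromo-3-(l-menthyloxy)-4,6-dimethyl-3a,7a-dihydroisobenzofuran-1(3H)-one F3. Palladium-catalysed hydrodebromination of the vinyl bromide (Pd(PPh3)4, Bu3SnH) would then return to 8.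

Step 7. Under the Lewis acid the silyl ether may be lost, a tertiary alcohol may ionise (pinacol-type shift), or C2 may epimerise through a vinyl sulfide. The fallback avoids Lewis acid altogether. From 13, NaBH4/KOH in aqueous ethanol should open the pseudo-ester and reduce the released C2 aldehyde as it forms; acidification then closes the lactone in the reversed sense to the cis-fused γ-lactone F4 (C7 carbonyl, O–CH2 on C2), with menthol released. PhSeNa (from PhSeSePh and NaBH4, DMF, 110 °C) would open F4 by SN2 attack at the lactone CH2 to the phenylselanyl acid F5. Bu3SnH/AIBN would replace selenium by hydrogen and rejoin the route at 15.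

Step 6. The bulky silyl ether next to the alkene may slow the osmylation or divert it to the other face (poor facial selectivity). The fallback osmylates before silylation. From 10, with both cis hydroxyls free as directing groups on the same face, OsO4/TMEDA should give the all-cis tetraol lactone acetal F6. The two secondary hydroxyls would then be told apart by sterics: TBSOTf/2,6-lutidine at −78 °C should silylate C6-OH (one quaternary neighbour) ahead of C4-OH (two quaternary neighbours), returning to 13.

**Further compounds**

F1 | step 3 | 3-bromo-4,6-dimethyl-2H-pyran-2-one | CC1=CC(C)=C(Br)C(=O)O1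
F2 | step 3 | bridged bromo cycloadduct (bromine on the bridgehead next to the lactone carbonyl, endo/exo mixture) | O=C1[C@@H]2[C@H]([C@H](O[C@@H]3C[C@H](C)CC[C@H]3C(C)C)O1)C4(C)C=C(C)C2(Br)C(=O)O4
F3 | step 3 | 7-bromo-3-(l-menthyloxy)-4,6-dimethyl-3a,7a-dihydroisobenzofuran-1(3H)-one | O=C1O[C@@H](O[C@@H]3C[C@H](C)CC[C@H]3C(C)C)[C@H]2[C@@H]1C(Br)=C(C)C=C2C
F4 | step 7 | cis-fused γ-lactone (C7 carbonyl on C1, O–CH2 on C2), C3/C4/C5 triol, C6-OTBS | O=C1[C@@H]2[C@H](CO1)[C@@](C)(O)[C@@H](O)[C@@](C)(O)[C@H]2O[Si](C)(C)C(C)(C)C
F5 | step 7 | phenylselanylmethyl acid (C1–CO2H, C2–CH2SePh) | OC(=O)[C@@H]1[C@H](C[Se]c2ccccc2)[C@@](C)(O)[C@@H](O)[C@@](C)(O)[C@H]1O[Si](C)(C)C(C)(C)C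
F6 | step 6 | all-cis C3/C4/C5/C6 tetraol lactone acetal | O=C1[C@@H]2[C@H]([C@H](O[C@@H]3C[C@H](C)CC[C@H]3C(C)C)O1)[C@@](C)(O)[C@@H](O)[C@@](C)(O)[C@H]2O
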